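**Retrosynthetic overview**

1. The coumarate ester and the two aldehydes come last: a drim-7-ene-1β,11,12-triol is silylated at the primary hydroxyls, esterified at O1 with silyl-protected p-coumaric acid, desilylated at C11/C12, doubly oxidised (Swern) and finally freed at the phenol.
2. The triol comes from a Δ7 11,12-diester, made by deconjugative protonation of the Δ8 diester; C12 is introduced by carbonylation of the enol triflate of a bicyclic 8-oxo-11-ester.
3. Key disconnection: the bicyclic β-keto ester is opened to an acyclic aldehyde–(Z)-enoate–methyl ester; one reductive cascade forms C1–C10 (ring A, first) and then C8–C9 (ring B, second).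
4. Enabling feature: the oxygen-bearing ring A carbon C1 and the quaternary ring-fusion carbon C10 are both acceptor carbons, because C10 is β to the C11 carbonyl on ring B carbon C9 (pattern O–C1–C10–C9–C11=O). A ketyl at C1 (polarity reversal) can therefore add to the C9=C10 enoate, and the enolate born at C9 closes ring B onto C8.
5. The acyclic precursor comes from 3,3-dimethylpent-4-enoic acid: auxiliary-controlled Michael addition (sets C5), β-keto ester → (E)-enol triflate → (Z)-β-methyl enoate, and hydroformylation (C1 aldehyde).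

Key step: step 8

Remark: drimane numbering is used for the bicyclic compounds (C11 on C9, C12 on C8); the target is read as 1β-O-acyl, 5α-H, 9α-H, 10β-CH3, that is (1R,5S,9R,10S), and 3,3-dimethylpent-4-enoic acid is taken as a commercial starting material.

**Route**

Step 1
Reactants: 1 3,3-dimethylpent-4-enoic acid; 2 (S)-4-benzyloxazolidin-2-one
Product: 4 (S)-4-benzyl-3-(3,3-dimethylpent-4-enoyl)oxazolidin-2-one, via mixed pivalic anhydride 3 (not isolated)
Conditions: t-BuCOCl, Et3N, THF, −20 °C; then 2, LiCl, rt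
Reagents that add atoms: none
Why: N-acylation of the LiCl-activated oxazolidinone by the mixed anhydride occurs at the less hindered acyl group and is the standard loading of this chiral auxiliary; no stereocentre is formed.

Step 2
Reactants: 4 (S)-4-benzyl-3-(3,3-dimethylpent-4-enoyl)oxazolidin-2-one; 5 methyl acrylate
Product: 6 methyl (4S)-5-[(4S)-4-benzyl-2-oxooxazolidin-3-yl]-4-(2-methylbut-3-en-2-yl)-5-oxopentanoate
Conditions: TiCl4, iPr2NEt, CH2Cl2, 0 °C; then 5, 0 °C
Reagents that add atoms: none
Why: Auxiliary-controlled Michael addition of the chelated (Z)-chlorotitanium enolate to the acrylate should occur on the enolate face remote from the benzyl group, which sets C5 as (S) and installs C6–C8 in one operation.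

Step 3
Reactants: 6 methyl (4S)-5-[(4S)-4-benzyl-2-oxooxazolidin-3-yl]-4-(2-methylbut-3-en-2-yl)-5-oxopentanoate
Product: 8 (2S)-5-methoxy-2-(2-methylbut-3-en-2-yl)-5-oxopentanoic acid, via peroxy acid 7 (not isolated)
Conditions: LiOH, H2O2, THF/H2O, 0 °C; then Na2SO3; HCl
Reagents that add atoms: hydrogen peroxide (OO)
Why: Hydroperoxide attacks the exocyclic imide carbonyl faster than hydroxide saponifies the methyl ester at 0 °C (chemoselective auxiliary hydrolysis), so the acid is released and the auxiliary recovered without enolising C5.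

Step 4
Reactants: 8 (2S)-5-methoxy-2-(2-methylbut-3-en-2-yl)-5-oxopentanoic acid; 9 3-tert-butoxy-3-oxopropanoic acid
Product: 12 1-tert-butyl 7-methyl (4S)-4-(2-methylbut-3-en-2-yl)-3-oxoheptanedioate, via acyl imidazolide 10 (not isolated), via acylmalonic half ester 11 (not isolated)
Conditions: carbonyldiimidazole, THF, rt; then 9, MgCl2, Et3N, MeCN, rt; aq. HCl
Reagents that add atoms: none
Why: Decarboxylative Claisen-type C-acylation of the magnesium malonate half-ester enolate by the acyl imidazolide runs under nearly neutral conditions, so the α-stereocentre C5 should not epimerise on the way to the tert-butyl β-keto ester.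

Step 5
Reactants: 12 1-tert-butyl 7-methyl (4S)-4-(2-methylbut-3-en-2-yl)-3-oxoheptanedioate
Product: 13 1-tert-butyl 7-methyl (2E,4S)-4-(2-methylbut-3-en-2-yl)-3-(trifluoromethylsulfonyloxy)hept-2-enedioate
Conditions: Me4NOH (aq), Tf2O, hexane/H2O, 5 °C
Reagents that add atoms: trifluoromethanesulfonic anhydride (O=S(=O)(OS(=O)(=O)C(F)(F)F)C(F)(F)F)
Why: O-sulfonylation of the β-keto ester enolate with a non-coordinating ammonium counter-ion (enol triflate formation) goes through the dipole-minimised enolate and should give the (E)-enol triflate, which places the ester cis to the C5 branch; C5 is not deprotonated under these conditions.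

Step 6
Reactants: 13 1-tert-butyl 7-methyl (2E,4S)-4-(2-methylbut-3-en-2-yl)-3-(trifluoromethylsulfonyloxy)hept-2-enedioate
Product: 14 1-tert-butyl 7-methyl (2Z,4R)-3-methyl-4-(2-methylbut-3-en-2-yl)hept-2-enedioate
Conditions: Me2Zn, Pd(PPh3)4 (cat.), THF, 0 °C to rt
Reagents that add atoms: dimethylzinc (C[Zn]C)
Why: Negishi coupling of an enol triflate proceeds with retention of alkene geometry, so the methyl group takes the place of the triflate and the (Z)-β-methyl enoate with the ester cis to C5 should result (the C5 descriptor changes only by the priority rules).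

Step 7
Reactants: 14 1-tert-butyl 7-methyl (2Z,4R)-3-methyl-4-(2-methylbut-3-en-2-yl)hept-2-enedioate
Product: 15 1-tert-butyl 7-methyl (2Z,4S)-3-methyl-4-(2-methyl-5-oxopentan-2-yl)hept-2-enedioate
Conditions: Rh(acac)(CO)2 (cat.), Xantphos, CO/H2 (1:1, 10 bar), toluene, 70 °C
Reagents that add atoms: carbon monoxide ([C-]#[O+])
Why: Rhodium-catalysed hydroformylation with a wide-bite-angle diphosphine puts the formyl group on the terminal carbon of the vinyl group (the internal carbon is neopentyl) and leaves the trisubstituted enoate alone, so the C1 aldehyde is unveiled without protecting groups.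

Step 8
Reactants: 15 1-tert-butyl 7-methyl (2Z,4S)-3-methyl-4-(2-methyl-5-oxopentan-2-yl)hept-2-enedioate
Product: 17 tert-butyl 1β-hydroxy-8-oxo-12-nordriman-11-oate (5α-H, 10β-CH3, keto form), via monocyclic samarium enolate 16 (not isolated)
Conditions: SmI2 (2.5 equiv), HMPA, THF, −78 °C to rt, high dilution; then aq. NH4Cl
Reagents that add atoms: none
Why: Proposed new method: SmI2–HMPA transfers one electron to the aldehyde (the most easily reduced group of 15), the C1 ketyl adds 6-exo-trig to C10, the β-carbon of the (Z)-enoate, a second electron converts the C9 radical into a trivalent samarium ester enolate that exists only at C9, and this enolate acylates the C8 methyl ester in a 6-(enolexo)-exo-trig Dieckmann closure driven by loss of methoxide and formation of the chelated β-keto ester enolate; the closest known reaction type is the SmI2 ketyl–olefin cyclisation onto β,β-disubstituted acrylates whose samarium enolate is trapped in the same flask by an intramolecular aldol addition, and only the ester acceptor is new. Ring A closes through a chair in which A(1,3) strain with the cis ester holds H5 in the plane of C9=C10, so the tether attacks the face that leaves C6 equatorial and the C10 methyl axial (H5 anti to CH3, 10S), while the HMPA-solvated O–Sm group sits pseudo-equatorial and trans to C9, which gives the 1β (1R) alcohol. Ring B then closes between the equatorial C5–C6 and C10–C9 bonds, so the decalin is trans-fused, and C9 remains an enolisable β-keto ester centre that is fixed in step 11. The step needs electron transfer to the aldehyde in preference to the enoate and the esters, and a single direction of acylation: the tert-butyl ester cannot serve as acyl acceptor and the aprotic medium keeps the enolate alive.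

Step 9
Reactants: 17 tert-butyl 1β-hydroxy-8-oxo-12-nordriman-11-oate
Product: 18 tert-butyl 1β-hydroxy-8-(trifluoromethylsulfonyloxy)-12-nordrim-8-en-11-oate
Conditions: NaH (1.05 equiv), THF, 0 °C; then PhNTf2, 0 °C to rt
Reagents that add atoms: N-phenylbis(trifluoromethanesulfonimide) (O=S(=O)(N(c1ccccc1)S(=O)(=O)C(F)(F)F)C(F)(F)F)
Why: The β-keto ester is far more acidic than the hindered 1β-alcohol, so one equivalent of NaH gives only the chelated enolate, which is O-sulfonylated to the C8 enol triflate (enol triflate formation) with C9 becoming sp2.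

Step 10
Reactants: 18 tert-butyl 1β-hydroxy-8-(trifluoromethylsulfonyloxy)-12-nordrim-8-en-11-oate
Product: 19 11-tert-butyl 12-methyl 1β-hydroxydrim-8-ene-11,12-dioate
Conditions: Pd(OAc)2 (cat.), dppf, CO (1 atm), MeOH, Et3N, DMF, 60 °C
Reagents that add atoms: carbon monoxide ([C-]#[O+]); methanol (CO)
Why: Palladium-catalysed alkoxycarbonylation of the enol triflate installs C12 as a methyl ester, and because the acylpalladium at C8 lies trans to C10 across the double bond the 1β-hydroxyl cannot capture it, so methanol is the only nucleophile.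

Step 11
Reactants: 19 11-tert-butyl 12-methyl 1β-hydroxydrim-8-ene-11,12-dioate
Product: 20 11-tert-butyl 12-methyl 1β-hydroxydrim-7-ene-11,12-dioate (9α-H)
Conditions: LiN(iPr)2 (2.5 equiv), THF/DMPU, −78 °C; then AcOH, −78 °C
Reagents that add atoms: none
Why: γ-Deprotonation at C7 gives the extended enolate of the C11 ester, and its kinetic α-protonation at C9 (deconjugative protonation of a dienolate) should occur axially from the α-face, anti to the C10 methyl group, which sets 9α-H and moves the alkene to C7=C8 in conjugation with the C12 ester.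

Step 12
Reactants: 20 11-tert-butyl 12-methyl 1β-hydroxydrim-7-ene-11,12-dioate
Product: 21 drim-7-ene-1β,11,12-triol
Conditions: LiAlH4, THF, 0 °C to rt; aq. NaOH work-up
Reagents that add atoms: none
Why: Hydride reduction converts the conjugated methyl ester (1,2-addition) and the tert-butyl ester into the primary alcohols at low temperature without moving the C7=C8 bond or touching any stereocentre.

Step 13
Reactants: 21 drim-7-ene-1β,11,12-triol
Product: 22 11,12-bis(tert-butyldimethylsilyloxy)drim-7-en-1β-ol
Conditions: TBSCl (2.2 equiv), imidazole, CH2Cl2, 0 °C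
Reagents that add atoms: tert-butyldimethylsilyl chloride (CC(C)(C)[Si](C)(C)Cl)
Why: The two primary hydroxyls are silylated much faster than the secondary 1β-hydroxyl next to the quaternary C10, so selective silyl ether formation should leave only O1 free.

Step 14
Reactants: 23 (E)-4-hydroxycinnamic acid (p-coumaric acid)
Product: 25 (E)-3-[4-(tert-butyldimethylsilyloxy)phenyl]prop-2-enoic acid, via bis-silylated coumarate 24 (not isolated)
Conditions: TBSCl (2.2 equiv), imidazole, DMF, rt; then AcOH, THF/H2O, rt
Reagents that add atoms: tert-butyldimethylsilyl chloride (CC(C)(C)[Si](C)(C)Cl)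
Why: Exhaustive silylation followed by mild aqueous acid hydrolyses only the labile silyl ester, which leaves the aryl silyl ether (phenol protection) and the (E)-alkene intact.

Step 15
Reactants: 22 11,12-bis(tert-butyldimethylsilyloxy)drim-7-en-1β-ol; 25 (E)-3-[4-(tert-butyldimethylsilyloxy)phenyl]prop-2-enoic acid
Product: 27 11,12-bis(tert-butyldimethylsilyloxy)drim-7-en-1β-yl (E)-3-[4-(tert-butyldimethylsilyloxy)phenyl]prop-2-enoate, via mixed trichlorobenzoic anhydride 26 (not isolated)
Conditions: 25, 2,4,6-Cl3C6H2COCl, Et3N, THF, rt; then 22, DMAP, toluene, 40 °C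
Reagents that add atoms: none
Why: Yamaguchi esterification through the mixed anhydride and the acylpyridinium ion acylates hindered secondary alcohols with retention at C1 and should not disturb the silyl ethers or the (E)-cinnamate geometry.

Step 16
Reactants: 27 11,12-bis(tert-butyldimethylsilyloxy)drim-7-en-1β-yl (E)-3-[4-(tert-butyldimethylsilyloxy)phenyl]prop-2-enoate
Product: 28 11,12-dihydroxydrim-7-en-1β-yl (E)-3-[4-(tert-butyldimethylsilyloxy)phenyl]prop-2-enoate
Conditions: camphorsulfonic acid (cat.), MeOH/CH2Cl2, 0 °C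
Reagents that add atoms: none
Why: Acid-catalysed methanolysis cleaves primary alkyl silyl ethers much faster than aryl silyl ethers (selective desilylation), so the 11,12-diol should be released while the phenol stays protected.

Step 17
Reactants: 28 11,12-dihydroxydrim-7-en-1β-yl (E)-3-[4-(tert-butyldimethylsilyloxy)phenyl]prop-2-enoate
Product: 29 11,12-dioxodrim-7-en-1β-yl (E)-3-[4-(tert-butyldimethylsilyloxy)phenyl]prop-2-enoate
Conditions: (COCl)2, DMSO, CH2Cl2, −78 °C; then Et3N, −78 to −20 °C
Reagents that add atoms: none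
Why: In the Swern oxidation both hydroxyls are converted into alkoxysulfonium ions at −78 °C before the base is added, which avoids lactol and lactone formation from the 1,4-diol, and the cold amine treatment should give the dialdehyde without epimerising C9.

Step 18
Reactants: 29 11,12-dioxodrim-7-en-1β-yl (E)-3-[4-(tert-butyldimethylsilyloxy)phenyl]prop-2-enoate
Product: 30 11,12-dioxodrim-7-en-1β-yl (E)-3-(4-hydroxyphenyl)prop-2-enoate (1β-(E)-p-coumaroyloxypolygodial)
Conditions: Bu4NF, AcOH (1:1), THF, 0 °C
Reagents that add atoms: none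
Why: Acetic acid-buffered fluoride cleaves the aryl silyl ether quickly at 0 °C (fluoride desilylation) under nearly neutral conditions that should leave the base-sensitive C9 centre, the enal and the coumarate ester untouched.

**Compound list**

1 | 3,3-dimethylpent-4-enoic acid | C=CC(C)(C)CC(=O)O | starting material
2 | (S)-4-benzyloxazolidin-2-one | O=C1N[C@@H](Cc2ccccc2)CO1 | starting material
3 | 3,3-dimethylpent-4-enoic pivalic anhydride | C=CC(C)(C)CC(=O)OC(=O)C(C)(C)C | intermediate
4 | (S)-4-benzyl-3-(3,3-dimethylpent-4-enoyl)oxazolidin-2-one | C=CC(C)(C)CC(=O)N1[C@@H](Cc2ccccc2)COC1=O | intermediate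
5 | methyl acrylate | C=CC(=O)OC | starting material
6 | methyl (4S)-5-[(4S)-4-benzyl-2-oxooxazolidin-3-yl]-4-(2-methylbut-3-en-2-yl)-5-oxopentanoate | COC(=O)CC[C@@H](C(C)(C)C=C)C(=O)N1[C@@H](Cc2ccccc2)COC1=O | intermediate
7 | (2S)-5-methoxy-2-(2-methylbut-3-en-2-yl)-5-oxopentaneperoxoic acid | COC(=O)CC[C@@H](C(C)(C)C=C)C(=O)OO | intermediate
8 | (2S)-5-methoxy-2-(2-methylbut-3-en-2-yl)-5-oxopentanoic acid | COC(=O)CC[C@@H](C(C)(C)C=C)C(=O)O | intermediate
9 | 3-tert-butoxy-3-oxopropanoic acid (mono-tert-butyl malonate) | CC(C)(C)OC(=O)CC(=O)O | starting material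
10 | methyl (4S)-5-(imidazol-1-yl)-4-(2-methylbut-3-en-2-yl)-5-oxopentanoate | COC(=O)CC[C@@H](C(C)(C)C=C)C(=O)n1ccnc1 | intermediate
11 | (4S)-2-(tert-butoxycarbonyl)-7-methoxy-4-(2-methylbut-3-en-2-yl)-3,7-dioxoheptanoic acid | COC(=O)CC[C@@H](C(C)(C)C=C)C(=O)C(C(=O)O)C(=O)OC(C)(C)C | intermediate
12 | 1-tert-butyl 7-methyl (4S)-4-(2-methylbut-3-en-2-yl)-3-oxoheptanedioate | COC(=O)CC[C@@H](C(C)(C)C=C)C(=O)CC(=O)OC(C)(C)C | intermediate
13 | 1-tert-butyl 7-methyl (2E,4S)-4-(2-methylbut-3-en-2-yl)-3-(trifluoromethylsulfonyloxy)hept-2-enedioate | COC(=O)CC[C@@H](C(C)(C)C=C)/C(OS(=O)(=O)C(F)(F)F)=C\C(=O)OC(C)(C)C | intermediate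
14 | 1-tert-butyl 7-methyl (2Z,4R)-3-methyl-4-(2-methylbut-3-en-2-yl)hept-2-enedioate (same spatial arrangement at C5 as in 13 and 15) | COC(=O)CC[C@@H](C(C)(C)C=C)/C(C)=C\C(=O)OC(C)(C)C | intermediate
15 | 1-tert-butyl 7-methyl (2Z,4S)-3-methyl-4-(2-methyl-5-oxopentan-2-yl)hept-2-enedioate | COC(=O)CC[C@@H](C(C)(C)CCC=O)/C(C)=C\C(=O)OC(C)(C)C | intermediate
16 | monocyclic diiodosamarium alkoxide and ester enolate (ring A closed, C1–O–SmI2, C9=C11(OtBu)–O–SmI2) | CC1(C)CC[C@@H](O[Sm](I)I)[C@](C)(C=C(O[Sm](I)I)OC(C)(C)C)[C@H]1CCC(=O)OC | intermediate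
17 | tert-butyl 1β-hydroxy-8-oxo-12-nordriman-11-oate (5α-H, 10β-CH3; keto form with 9α-H drawn, C9 epimerisable) | CC1(C)CC[C@@H](O)[C@]2(C)[C@@H](C(=O)OC(C)(C)C)C(=O)CC[C@@H]12 | intermediate
18 | tert-butyl 1β-hydroxy-8-(trifluoromethylsulfonyloxy)-12-nordrim-8-en-11-oate | CC1(C)CC[C@@H](O)[C@]2(C)C(C(=O)OC(C)(C)C)=C(OS(=O)(=O)C(F)(F)F)CC[C@@H]12 | intermediate
19 | 11-tert-butyl 12-methyl 1β-hydroxydrim-8-ene-11,12-dioate | CC1(C)CC[C@@H](O)[C@]2(C)C(C(=O)OC(C)(C)C)=C(C(=O)OC)CC[C@@H]12 | intermediate
20 | 11-tert-butyl 12-methyl 1β-hydroxydrim-7-ene-11,12-dioate (9α-H) | CC1(C)CC[C@@H](O)[C@]2(C)[C@@H](C(=O)OC(C)(C)C)C(C(=O)OC)=CC[C@@H]12 | intermediate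
21 | drim-7-ene-1β,11,12-triol | CC1(C)CC[C@@H](O)[C@]2(C)[C@@H](CO)C(CO)=CC[C@@H]12 | intermediate
22 | 11,12-bis(tert-butyldimethylsilyloxy)drim-7-en-1β-ol | CC1(C)CC[C@@H](O)[C@]2(C)[C@@H](CO[Si](C)(C)C(C)(C)C)C(CO[Si](C)(C)C(C)(C)C)=CC[C@@H]12 | intermediate
23 | (E)-4-hydroxycinnamic acid (p-coumaric acid) | OC(=O)/C=C/c1ccc(O)cc1 | starting material
24 | tert-butyldimethylsilyl (E)-3-[4-(tert-butyldimethylsilyloxy)phenyl]prop-2-enoate | CC(C)(C)[Si](C)(C)OC(=O)/C=C/c1ccc(O[Si](C)(C)C(C)(C)C)cc1 | intermediate
25 | (E)-3-[4-(tert-butyldimethylsilyloxy)phenyl]prop-2-enoic acid | OC(=O)/C=C/c1ccc(O[Si](C)(C)C(C)(C)C)cc1 | intermediate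
26 | (E)-3-[4-(tert-butyldimethylsilyloxy)phenyl]prop-2-enoic 2,4,6-trichlorobenzoic anhydride | O=C(/C=C/c1ccc(O[Si](C)(C)C(C)(C)C)cc1)OC(=O)c1c(Cl)cc(Cl)cc1Cl | intermediate
27 | 11,12-bis(tert-butyldimethylsilyloxy)drim-7-en-1β-yl (E)-3-[4-(tert-butyldimethylsilyloxy)phenyl]prop-2-enoate | CC1(C)CC[C@@H](OC(=O)/C=C/c2ccc(O[Si](C)(C)C(C)(C)C)cc2)[C@]2(C)[C@@H](CO[Si](C)(C)C(C)(C)C)C(CO[Si](C)(C)C(C)(C)C)=CC[C@@H]12 | intermediate
28 | 11,12-dihydroxydrim-7-en-1β-yl (E)-3-[4-(tert-butyldimethylsilyloxy)phenyl]prop-2-enoate | CC1(C)CC[C@@H](OC(=O)/C=C/c2ccc(O[Si](C)(C)C(C)(C)C)cc2)[C@]2(C)[C@@H](CO)C(CO)=CC[C@@H]12 | intermediate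
29 | 11,12-dioxodrim-7-en-1β-yl (E)-3-[4-(tert-butyldimethylsilyloxy)phenyl]prop-2-enoate | CC1(C)CC[C@@H](OC(=O)/C=C/c2ccc(O[Si](C)(C)C(C)(C)C)cc2)[C@]2(C)[C@@H](C=O)C(C=O)=CC[C@@H]12 | intermediate
30 | 11,12-dioxodrim-7-en-1β-yl (E)-3-(4-hydroxyphenyl)prop-2-enoate, (1R,5S,9R,10S) | CC1(C)CC[C@@H](OC(=O)/C=C/c2ccc(O)cc2)[C@]2(C)[C@@H](C=O)C(C=O)=CC[C@@H]12 | target

**Step count and risks**

Total step count: 18. Longest linear sequence: 17 steps (steps 1–13 and 15–18, from acid 1).

Steps most likely to fail:

1. Step 8 (proposed cascade). The trivalent samarium enolate may be protonated, or may acylate the methyl ester too slowly, so that ring B does not close in the reductive step; simple reduction or pinacol coupling of the aldehyde could also compete. The fallback sets out from 15. The known protic variant of the ketyl–olefin cyclisation (SmI2, HMPA, THF, t-BuOH, −78 °C) should stop after ring A and give methyl 3-[(1S,2R,3R)-2-(2-tert-butoxy-2-oxoethyl)-3-hydroxy-2,6,6-trimethylcyclohexyl]propanoate F1 with the same C1 and C10 configurations. A classical Dieckmann condensation (KOtBu, THF, 0 °C to rt, acidic work-up) then closes ring B; the only productive mode is attack of the C9 tert-butyl ester enolate on the methyl ester, because a tert-butyl ester is not acylated. The route is rejoined at 17.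

2. Step 5. The (E)-selectivity of the O-sulfonylation may erode, because the (E)-isomer carries the bulky C5 branch cis to the ester; a wrong enoate geometry would be expected to reverse the facial preference of the ring A closure in step 8. The fallback sets out from 12. O-sulfonylation under chelating conditions (aq. LiOH, Tf2O, 5 °C) should give the unencumbered 1-tert-butyl 7-methyl (2Z,4S)-4-(2-methylbut-3-en-2-yl)-3-(trifluoromethylsulfonyloxy)hept-2-enedioate F2. Anti-elimination with LiN(SiMe3)2 (THF, −78 °C) gives the alkynoate 1-tert-butyl 7-methyl (4S)-4-(2-methylbut-3-en-2-yl)hept-2-ynedioate F3. Syn-addition of Me2CuLi (THF, −78 °C, protonation at −78 °C) places CH3 and H cis, and therefore the ester cis to C5. The route is rejoined at 14.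

3. Step 2. The neopentyl-type titanium enolate may be too unreactive toward the acrylate, with oligomerisation of the acceptor taking over. The fallback sets out from 4. Alkylation of the sodium enolate (NaN(SiMe3)2, THF, −78 °C) with propargyl bromide follows the same facial rule and gives (S)-4-benzyl-3-[(2S)-2-(2-methylbut-3-en-2-yl)pent-4-ynoyl]oxazolidin-2-one F4. Hydroboration of the terminal alkyne with dicyclohexylborane and oxidation with NaBO3 gives (S)-4-benzyl-3-[(2S)-2-(2-methylbut-3-en-2-yl)-5-oxopentanoyl]oxazolidin-2-one F5; the vinyl group on the quaternary carbon reacts far more slowly. Pinnick oxidation (NaClO2, NaH2PO4, 2-methylbut-2-ene) gives (4S)-5-[(4S)-4-benzyl-2-oxooxazolidin-3-yl]-4-(2-methylbut-3-en-2-yl)-5-oxopentanoic acid F6. Methylation with Me3SiCHN2 in MeOH rejoins the route at 6.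

Further compounds
F1 | step 8 | methyl 3-[(1S,2R,3R)-2-(2-tert-butoxy-2-oxoethyl)-3-hydroxy-2,6,6-trimethylcyclohexyl]propanoate | CC1(C)CC[C@@H](O)[C@](C)(CC(=O)OC(C)(C)C)[C@H]1CCC(=O)OC
F2 | step 5 | 1-tert-butyl 7-methyl (2Z,4S)-4-(2-methylbut-3-en-2-yl)-3-(trifluoromethylsulfonyloxy)hept-2-enedioate | COC(=O)CC[C@@H](C(C)(C)C=C)/C(OS(=O)(=O)C(F)(F)F)=C/C(=O)OC(C)(C)C
F3 | step 5 | 1-tert-butyl 7-methyl (4S)-4-(2-methylbut-3-en-2-yl)hept-2-ynedioate | COC(=O)CC[C@@H](C(C)(C)C=C)C#CC(=O)OC(C)(C)C
F4 | step 2 | (S)-4-benzyl-3-[(2S)-2-(2-methylbut-3-en-2-yl)pent-4-ynoyl]oxazolidin-2-one | C#CC[C@@H](C(C)(C)C=C)C(=O)N1[C@@H](Cc2ccccc2)COC1=O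
F5 | step 2 | (S)-4-benzyl-3-[(2S)-2-(2-methylbut-3-en-2-yl)-5-oxopentanoyl]oxazolidin-2-one | O=CCC[C@@H](C(C)(C)C=C)C(=O)N1[C@@H](Cc2ccccc2)COC1=O
F6 | step 2 | (4S)-5-[(4S)-4-benzyl-2-oxooxazolidin-3-yl]-4-(2-methylbut-3-en-2-yl)-5-oxopentanoic acid | OC(=O)CC[C@@H](C(C)(C)C=C)C(=O)N1[C@@H](Cc2ccccc2)COC1=O
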